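Take a ratio first: theta holds ten times the starting complex of gamma at the same equivalents. If the exchange is an encounter with incoming ligand, the fraction of the charge exchanged should follow concentration times time, and time alone should tell you little. So gamma at 3.00 min stands at 0.300 min of the ligand clock, the charged concentration of incoming ligand times the time, counted in minutes of theta.

| setting | gamma | theta | delta | Wednesday's | Monday's | Thursday's | Sunday's | Tuesday's |
|---|---|---|---|---|---|---|---|---|
| starting complex | 0.0018 M | 0.018 M | 0.010 M | 0.0025 M | 0.020 M | 0.0050 M | 0.015 M | 0.010 M |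
| incoming ligand | 1.5 equiv | 1.5 equiv | 1.5 equiv | 0.380 equiv | 1.50 equiv | 1.50 equiv | 0.750 equiv | 1.50 equiv |
| leaving ligand | 1 equiv | 1 equiv | 1.8 equiv | 1.00 equiv | 1.00 equiv | 1.00 equiv | 2.00 equiv | 1.00 equiv |
| remark | run made earlier | run made earlier | run made earlier |  |  |  |  |  |
| time |  |  |  | 3.0 min | 3.0 min | 3.0 min | 3.0 min | 3.0 min |

| run | time / min | complex with one exchanged / % | starting complex / % |
|---|---|---|---|
| gamma | 0.250 | 3.0 | 67.9 |
| gamma | 0.417 | 2.7 | 66.6 |
| gamma | 0.667 | 5.4 | 65.1 |
| gamma | 1.00 | 6.9 | 63.9 |
| gamma | 2.00 | 12.9 | 58.7 |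
| gamma | 3.00 | 19.1 | 54.2 |
| theta | 0.200 | 14.1 | 57.7 |
| theta | 0.667 | 32.9 | 42.7 |
| theta | 1.00 | 41.8 | 36.4 |
| theta | 1.50 | 50.2 | 29.1 |
| theta | 2.50 | 62.6 | 20.9 |
| theta | 3.00 | 65.3 | 18.6 |
| delta | 0.667 | 22.9 | 51.8 |
| delta | 1.33 | 35.4 | 41.6 |
| delta | 2.00 | 45.1 | 34.5 |
| delta | 2.50 | 49.5 | 31.3 |
| delta | 3.00 | 54.5 | 27.8 |

(each reading ± 0.5 percentage points)

- ranking by amount of complex with one exchanged, in percent of the starting complex charged, from high to low, at 3.0 min (Wednesday's / Monday's / Thursday's / Sunday's / Tuesday's)
- the amount of complex with one exchanged, in percent of the starting complex charged of the flask you put first, at 3.0 min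
- the amount of complex with one exchanged, in percent of the starting complex charged of the flask you put last, at 3.0 min

Test it: theta's chord at that clock reads 18.1 % of complex with one exchanged, and gamma reads 19.1 %, which is fair for a chord. But the dormant form is a first-order step with no such clock. Gamma's first reading answers this: 29.1 % of the charge is already outside the two read forms at 0.250 min, which I take as dormant form, whereas the later decline of starting complex corresponds to a half-life of 8.46 min. Read so, this is a pre-equilibrium, quicker than the exchange, so the clock survives it. And leaving ligand? Delta, with 1.8 equiv, reaches 54.5 % at 1.67 min, where theta's chord gives 52.3 %, so no slowing shows.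

Tuesday's shares that clock. Monday's, at 3.33 min, lies past theta's end, and theta's last slope gives 67.1 %. Thursday's, at 0.833 min, gives 37.3 %. Sunday's shows 1.25 min, but with 0.750 equiv of incoming ligand charged, each exchange takes a larger share of it than in theta. Averaging the rate penalty at theta's level of 41.8 % gives a factor 0.807, hence 1.01 min and about 41.8 %, ahead of Thursday's. In Wednesday's, incoming ligand is the limiting reagent and the clock reads 0.106 min. Gamma's straight line gives 6.72 % and theta's first reading gives 7.44 %. I take theta's, since its clock lies nearer.

The forecast, holding that “Wednesday is ligand-starved”, gives Monday's > Tuesday's > Sunday's > Thursday's > Wednesday's, with 67 % and 6.7 %, the last below my figure.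

The flasks give Monday's > Tuesday's > Sunday's > Thursday's > Wednesday's, with Monday's at 67.2 %, Sunday's at 40.8 %, Thursday's at 37.2 % and Wednesday's at 7.40 %.

    complex with one exchanged + incoming ligand ⇌ leaving ligand + complex with two exchanged (K = 0.270, k = 0.570 M⁻¹ s⁻¹)
    complex with two exchanged + incoming ligand ⇌ leaving ligand + complex with three exchanged (K = 5.50, k = 0.0290 M⁻¹ s⁻¹)
    starting complex + incoming ligand ⇌ leaving ligand + complex with one exchanged (K = 19.0, k = 0.760 M⁻¹ s⁻¹)
    starting complex ⇌ dormant form (K = 0.450, k = 0.170 s⁻¹)

In Monday's, the forward second exchange by itself, at charged concentrations, gives complex with one exchanged a half-life of 0.68 min, short against 3.0 min, yet complex with two exchanged stands at 6.76 %. Monday's charge is twice Tuesday's, so Monday's at 1.50 min shares Tuesday's clock of 1.67 min, and Monday's then holds 53.3 % of complex with one exchanged against Tuesday's 53.3 %.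

Readings and results stem from a simulated flask for an exercise; scatter was added.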